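**Retrosynthetic overview**
- The lactol stereocentre is released last by hydrogenolysis of an (R)-1-phenylethyl pseudoester whose (S)-acetal epimer has been separated from its diastereomer; the two benzyl ethers fall in the same step.
- The seven-membered depsidone lactone (formed second) comes from carbodiimide lactonisation of a 2-aryloxybenzoic acid; the five-membered lactol ring (formed first) closes spontaneously when the ring B 2-formylbenzoic acid is unmasked.
- The diaryl ether comes from SNAr of a ring B phenol on a ring A fluoride flanked by formyl and ester groups.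
- Ring B comes from 2,4-dihydroxybenzoic acid. The key C–C bond is an intermolecular Mannich reaction that joins the arene to the iminium carbon (the future CH2OH); a Dakin-type oxidation and an ortho-formylation complete the ring.
- Ring A comes from 3,5-difluorotoluene by lithiation/formylation, SNAr with benzyl alcohol, bromination and carboxylation.

Assumption: the (S)-lactol carbon is the only stereocentre and is configurationally labile in solution (ring–chain tautomerism), so it is fixed as a separable acetal and freed only in the last, neutral step; the product must be kept cold, neutral and aprotic.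

**Ring A**

Step 1
Reactants: 1 3,5-difluorotoluene
Product: 4 2,6-difluoro-4-methylbenzaldehyde, via aryllithium 2 (not isolated), via lithium hemiaminalate 3 (not isolated)
Conditions: n-BuLi, THF, −78 °C; DMF, −78 → 0 °C; aq. HCl
Reagents that add atoms: N,N-dimethylformamide, CN(C)C=O
Why: The C–H between the two fluorines is the most acidic site (doubly fluorine-directed ortho-lithiation), and the aryllithium is formylated by DMF through the hemiaminalate (Bouveault formylation).

Step 2
Reactants: 4 2,6-difluoro-4-methylbenzaldehyde
Product: 5 2-(benzyloxy)-6-fluoro-4-methylbenzaldehyde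
Conditions: BnOH (1.0 equiv), NaH, THF, 0 °C → rt
Reagents that add atoms: benzyl alcohol, OCc1ccccc1
Why: SNAr of benzyl oxide on a fluoride ortho to the formyl group; the two fluorides are equivalent and the first alkoxy group deactivates the ring against a second substitution.

Step 3
Reactants: 5 2-(benzyloxy)-6-fluoro-4-methylbenzaldehyde
Product: 6 6-(benzyloxy)-3-bromo-2-fluoro-4-methylbenzaldehyde
Conditions: NBS, MeCN, rt, dark
Reagents that add atoms: N-bromosuccinimide, O=C1CCC(=O)N1Br
Why: Electrophilic aromatic bromination goes para to the benzyloxy group (also ortho to F and CH3, meta to CHO), the most activated free position, under polar non-radical conditions that spare the benzylic CH3 and OCH2Ph.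

Step 4
Reactants: 6 6-(benzyloxy)-3-bromo-2-fluoro-4-methylbenzaldehyde
Product: 10 4-(benzyloxy)-2-fluoro-3-formyl-6-methylbenzoic acid, via amino alkoxide 7 (not isolated), via aryllithium 8 (not isolated), via lithium carboxylate 9 (not isolated)
Conditions: morpholine, n-BuLi, THF, −78 °C, then 6; n-BuLi, −78 °C; CO2, −78 °C → rt; aq. HCl
Reagents that add atoms: carbon dioxide, O=C=O
Why: Lithium morpholide masks the aldehyde as an α-amino alkoxide (Comins in situ protection), bromine–lithium exchange at −78 °C is faster than LiF loss from the ortho-fluoroaryllithium, and CO2 traps the anion; acid work-up returns the aldehyde.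

Step 5
Reactants: 10 4-(benzyloxy)-2-fluoro-3-formyl-6-methylbenzoic acid
Product: 11 allyl 4-(benzyloxy)-2-fluoro-3-formyl-6-methylbenzoate
Conditions: allyl bromide, KHCO3, DMF, rt
Reagents that add atoms: allyl bromide, C=CCBr
Why: SN2 O-alkylation of the carboxylate is insensitive to the two ortho substituents that would block a Fischer esterification, and the allyl ester is later removed by palladium without touching benzyl ethers or aldehydes.

**Ring B**

Step 6
Reactants: 12 2,4-dihydroxybenzoic acid
Product: 13 allyl 2,4-dihydroxybenzoate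
Conditions: allyl bromide, KHCO3, DMF, 40 °C
Reagents that add atoms: allyl bromide, C=CCBr
Why: Bicarbonate deprotonates only the carboxylic acid, so SN2 alkylation gives the ester and leaves both phenols free.

Step 7
Reactants: 13 allyl 2,4-dihydroxybenzoate
Product: 15 allyl 5-formyl-2,4-dihydroxybenzoate, via iminium chloride 14 (not isolated)
Conditions: POCl3, DMF, MeCN, 0 → 50 °C; H2O, 50 °C
Reagents that add atoms: N,N-dimethylformamide, CN(C)C=O; water, O
Why: Vilsmeier–Haack formylation, in which the bulky chloroiminium ion attacks C-5 (para to the 2-OH, ortho to the 4-OH) rather than the flanked C-3, which stays free for the next step.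

Step 8
Reactants: 15 allyl 5-formyl-2,4-dihydroxybenzoate
Product: 16 allyl 3-[(dimethylamino)methyl]-5-formyl-2,4-dihydroxybenzoate
Conditions: Eschenmoser's salt (Me2N=CH2 iodide), K2CO3, MeCN, rt
Reagents that add atoms: N,N-dimethylmethyleneiminium iodide, C=[N+](C)C.[I-]
Why: Intermolecular Mannich reaction: C-3 is the only activated position left, ortho to both phenoxide oxygens and meta to both carbonyl groups, so the preformed iminium ion forms the new aryl–CH2 bond there, and this carbon becomes the CH2OH of the target.

Step 9
Reactants: 16 allyl 3-[(dimethylamino)methyl]-5-formyl-2,4-dihydroxybenzoate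
Product: 18 allyl 3-[(benzyloxy)methyl]-5-formyl-2,4-dihydroxybenzoate, via ammonium iodide 17 (not isolated)
Conditions: MeI, acetone, rt; concentrate; BnOH (solvent), NaHCO3, 80 °C
Reagents that add atoms: benzyl alcohol, OCc1ccccc1
Why: Exhaustive N-methylation makes trimethylamine a leaving group, which benzyl alcohol replaces in a phenoxide-assisted elimination–addition at the benzylic carbon (Mannich-base exchange); bicarbonate is too weak to transesterify the allyl ester.

Step 10
Reactants: 18 allyl 3-[(benzyloxy)methyl]-5-formyl-2,4-dihydroxybenzoate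
Product: 19 allyl 2,4-bis(allyloxy)-3-[(benzyloxy)methyl]-5-formylbenzoate
Conditions: allyl bromide (2.5 equiv), K2CO3, DMF, 60 °C
Reagents that add atoms: allyl bromide, C=CCBr
Why: Williamson etherification of both chelated phenols; these allyl ethers come off later together with the allyl esters in one palladium step.

Step 11
Reactants: 19 allyl 2,4-bis(allyloxy)-3-[(benzyloxy)methyl]-5-formylbenzoate
Product: 21 allyl 2,4-bis(allyloxy)-3-[(benzyloxy)methyl]-5-hydroxybenzoate, via aryl formate 20 (not isolated)
Conditions: mCPBA (1.2 equiv), CH2Cl2, 0 °C → rt; then MeOH, Et3N (cat.), 0 °C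
Reagents that add atoms: 3-chloroperoxybenzoic acid, OOC(=O)c1cccc(Cl)c1
Why: Baeyer–Villiger (Dakin-type) oxidation: the 2,4-dialkoxyaryl group migrates faster than the inductively deactivated allyl C=C bonds are epoxidised, and mild methanolysis of the formate frees the phenol that becomes the diaryl ether oxygen.

Step 12
Reactants: 21 allyl 2,4-bis(allyloxy)-3-[(benzyloxy)methyl]-5-hydroxybenzoate
Product: 23 allyl 2,4-bis(allyloxy)-3-[(benzyloxy)methyl]-6-formyl-5-hydroxybenzoate, via hydroxymethyl phenol 22 (not isolated)
Conditions: MgCl2, Et3N, (CH2O)n, MeCN, reflux; aq. HCl work-up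
Reagents that add atoms: formaldehyde (from paraformaldehyde), C=O
Why: Casnati–Skattebøl ortho-formylation: the magnesium phenoxide delivers formaldehyde to the only free ring position (ortho to OH), and the benzylic alkoxide is oxidised by hydride transfer to a second formaldehyde; this carbon becomes the lactol carbon.

**Fragment union and endgame**

Step 13
Reactants: 11 allyl 4-(benzyloxy)-2-fluoro-3-formyl-6-methylbenzoate; 23 allyl 2,4-bis(allyloxy)-3-[(benzyloxy)methyl]-6-formyl-5-hydroxybenzoate
Product: 24 allyl 2,4-bis(allyloxy)-5-[2-(allyloxycarbonyl)-5-(benzyloxy)-6-formyl-3-methylphenoxy]-3-[(benzyloxy)methyl]-6-formylbenzoate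
Conditions: K2CO3, DMF, 60 °C
Reagents that add atoms: none
Why: SNAr: the fluoride of 11 is activated by an ortho-formyl and an ortho-ester group, and 23 has a single free phenol, so the diaryl ether forms with defined regiochemistry.

Step 14
Reactants: 24 tetra-allyl diaryl ether
Product: 25 4-(benzyloxy)-2-({6-[(benzyloxy)methyl]-3,5,7-trihydroxy-1-oxo-1,3-dihydro-2-benzofuran-4-yl}oxy)-3-formyl-6-methylbenzoic acid (racemic lactol)
Conditions: Pd(PPh3)4 (10 mol %), morpholine (12 equiv), THF, rt; aq. HCl work-up
Reagents that add atoms: none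
Why: Tsuji–Trost deallylation with zerovalent palladium and morpholine as allyl acceptor removes all four allyl groups under neutral conditions, and the freed 2-formylbenzoic acid of ring B closes spontaneously to the 3-hydroxyphthalide (first new ring), racemic at the lactol carbon.

Step 15
Reactants: 25 lactol acid
Product: 26 4-(benzyloxy)-2-({6-[(benzyloxy)methyl]-5,7-dihydroxy-1-oxo-3-[(1R)-1-phenylethoxy]-1,3-dihydro-2-benzofuran-4-yl}oxy)-3-formyl-6-methylbenzoic acid (mixture of the two epimers at C-3 of the phthalide)
Conditions: (R)-1-phenylethanol (5 equiv), PPTS (cat.), 4 Å MS, toluene, 60 °C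
Reagents that add atoms: (R)-1-phenylethanol, C[C@@H](O)c1ccccc1
Why: Acid-catalysed pseudoester (acetal) formation of the lactol with the chiral alcohol gives both epimers at the acetal carbon, which are now diastereomers, while the di-ortho-substituted benzoic acid does not esterify under these conditions.

Step 16
Reactants: 26 pseudoester acid (mixture of the two acetal epimers)
Product: 27 protected depsidone pseudoester (mixture of the two acetal epimers): salazinic acid bearing a benzyl ether on the ring A phenol and on the CH2OH oxygen plus an (R)-1-phenylethyl group on the lactol oxygen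
Conditions: DCC, DMAP (cat.), CH2Cl2 (0.005 M), rt
Reagents that add atoms: none
Why: Steglich-type carbodiimide lactonisation: only the 5-OH of the phthalide can reach the activated ring A acid (seven-membered depsidone ring, second new ring), and the acetal carbon is untouched without acid, so both epimers are carried through unchanged.

Step 17
Reactants: 27 protected depsidone pseudoester (mixture of the two acetal epimers)
Product: 28 protected depsidone pseudoester as the single (S)-acetal epimer carrying the (R)-1-phenylethyl group
Conditions: flash chromatography (SiO2, hexane/EtOAc), configuration assigned by X-ray against the known (R) centre of the auxiliary; the separated (R)-acetal epimer is returned to the mixture 27 with PPTS (cat.) and (R)-1-phenylethanol (1 equiv) in toluene at 60 °C and separated again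
Reagents that add atoms: none
Why: Resolution through covalent diastereomers: the two acetal epimers differ in physical properties and are configurationally stable without acid, so their separation fixes the lactol carbon as (S), while acid-catalysed acetal exchange through the acyloxycarbenium ion recycles the unwanted epimer.

Step 18
Reactants: 28 protected depsidone pseudoester, (S)-acetal
Product: 29 salazinic acid, (S)-lactol (CNP0166154.1)
Conditions: H2 (1 atm), 10% Pd/C, EtOAc, rt, stopped at full conversion; filter and evaporate cold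
Reagents that add atoms: none
Why: Hydrogenolysis cleaves the unhindered benzylic C–O bonds of the two benzyl ethers and the PhCH(CH3)–O bond of the auxiliary much faster than the hindered, electron-poor C–O bonds at the acetal carbon, so the (S)-lactol is released with retention under neutral, aprotic conditions.

**Compound list**

1 | 3,5-difluorotoluene | Cc1cc(F)cc(F)c1 | starting material
2 | (2,6-difluoro-4-methylphenyl)lithium | [Li]c1c(F)cc(C)cc1F | intermediate
3 | lithium (2,6-difluoro-4-methylphenyl)(dimethylamino)methanolate | CN(C)C(O[Li])c1c(F)cc(C)cc1F | intermediate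
4 | 2,6-difluoro-4-methylbenzaldehyde | Cc1cc(F)c(C=O)c(F)c1 | intermediate
5 | 2-(benzyloxy)-6-fluoro-4-methylbenzaldehyde | Cc1cc(F)c(C=O)c(OCc2ccccc2)c1 | intermediate
6 | 6-(benzyloxy)-3-bromo-2-fluoro-4-methylbenzaldehyde | Cc1cc(OCc2ccccc2)c(C=O)c(F)c1Br | intermediate
7 | lithium [6-(benzyloxy)-3-bromo-2-fluoro-4-methylphenyl](morpholin-4-yl)methanolate | Cc1cc(OCc2ccccc2)c(C(O[Li])N2CCOCC2)c(F)c1Br | intermediate
8 | aryllithium from 7 (Li in place of Br) | Cc1cc(OCc2ccccc2)c(C(O[Li])N2CCOCC2)c(F)c1[Li] | intermediate
9 | lithium carboxylate from 8 (CO2Li in place of Li) | Cc1cc(OCc2ccccc2)c(C(O[Li])N2CCOCC2)c(F)c1C(=O)O[Li] | intermediate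
10 | 4-(benzyloxy)-2-fluoro-3-formyl-6-methylbenzoic acid | Cc1cc(OCc2ccccc2)c(C=O)c(F)c1C(=O)O | intermediate
11 | allyl 4-(benzyloxy)-2-fluoro-3-formyl-6-methylbenzoate | Cc1cc(OCc2ccccc2)c(C=O)c(F)c1C(=O)OCC=C | intermediate
12 | 2,4-dihydroxybenzoic acid | OC(=O)c1ccc(O)cc1O | starting material
13 | allyl 2,4-dihydroxybenzoate | C=CCOC(=O)c1ccc(O)cc1O | intermediate
14 | aryl iminium chloride (ArCH=NMe2 chloride at C-5 of 13) | C=CCOC(=O)c1cc(C=[N+](C)C)c(O)cc1O.[Cl-] | intermediate
15 | allyl 5-formyl-2,4-dihydroxybenzoate | C=CCOC(=O)c1cc(C=O)c(O)cc1O | intermediate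
16 | allyl 3-[(dimethylamino)methyl]-5-formyl-2,4-dihydroxybenzoate | C=CCOC(=O)c1cc(C=O)c(O)c(CN(C)C)c1O | intermediate
17 | trimethylammonium iodide of 16 | C=CCOC(=O)c1cc(C=O)c(O)c(C[N+](C)(C)C)c1O.[I-] | intermediate
18 | allyl 3-[(benzyloxy)methyl]-5-formyl-2,4-dihydroxybenzoate | C=CCOC(=O)c1cc(C=O)c(O)c(COCc2ccccc2)c1O | intermediate
19 | allyl 2,4-bis(allyloxy)-3-[(benzyloxy)methyl]-5-formylbenzoate | C=CCOC(=O)c1cc(C=O)c(OCC=C)c(COCc2ccccc2)c1OCC=C | intermediate
20 | allyl 2,4-bis(allyloxy)-3-[(benzyloxy)methyl]-5-(formyloxy)benzoate | C=CCOC(=O)c1cc(OC=O)c(OCC=C)c(COCc2ccccc2)c1OCC=C | intermediate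
21 | allyl 2,4-bis(allyloxy)-3-[(benzyloxy)methyl]-5-hydroxybenzoate | C=CCOC(=O)c1cc(O)c(OCC=C)c(COCc2ccccc2)c1OCC=C | intermediate
22 | allyl 2,4-bis(allyloxy)-3-[(benzyloxy)methyl]-5-hydroxy-6-(hydroxymethyl)benzoate | C=CCOC(=O)c1c(CO)c(O)c(OCC=C)c(COCc2ccccc2)c1OCC=C | intermediate
23 | allyl 2,4-bis(allyloxy)-3-[(benzyloxy)methyl]-6-formyl-5-hydroxybenzoate | C=CCOC(=O)c1c(C=O)c(O)c(OCC=C)c(COCc2ccccc2)c1OCC=C | intermediate
24 | allyl 2,4-bis(allyloxy)-5-[2-(allyloxycarbonyl)-5-(benzyloxy)-6-formyl-3-methylphenoxy]-3-[(benzyloxy)methyl]-6-formylbenzoate | C=CCOC(=O)c1c(C)cc(OCc2ccccc2)c(C=O)c1Oc1c(C=O)c(C(=O)OCC=C)c(OCC=C)c(COCc2ccccc2)c1OCC=C | intermediate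
25 | 4-(benzyloxy)-2-({6-[(benzyloxy)methyl]-3,5,7-trihydroxy-1-oxo-1,3-dihydro-2-benzofuran-4-yl}oxy)-3-formyl-6-methylbenzoic acid, racemic lactol | Cc1cc(OCc2ccccc2)c(C=O)c(Oc2c(O)c(COCc3ccccc3)c(O)c3c2C(O)OC3=O)c1C(=O)O | intermediate
26 | 4-(benzyloxy)-2-({6-[(benzyloxy)methyl]-5,7-dihydroxy-1-oxo-3-[(1R)-1-phenylethoxy]-1,3-dihydro-2-benzofuran-4-yl}oxy)-3-formyl-6-methylbenzoic acid, both acetal epimers | Cc1cc(OCc2ccccc2)c(C=O)c(Oc2c(O)c(COCc3ccccc3)c(O)c3c2C(O[C@H](C)c2ccccc2)OC3=O)c1C(=O)O | intermediate
27 | protected depsidone pseudoester, both acetal epimers, (R)-1-phenylethyl (salazinic acid with benzyl ethers on the ring A phenol and the CH2OH oxygen) | Cc1cc(OCc2ccccc2)c(C=O)c2c1C(=O)Oc1c(COCc3ccccc3)c(O)c3c(c1O2)C(O[C@H](C)c1ccccc1)OC3=O | intermediate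
28 | protected depsidone pseudoester, (S)-acetal, (R)-1-phenylethyl | Cc1cc(OCc2ccccc2)c(C=O)c2c1C(=O)Oc1c(COCc3ccccc3)c(O)c3c(c1O2)[C@@H](O[C@H](C)c1ccccc1)OC3=O | intermediate
29 | salazinic acid, (S)-lactol | Cc1cc(O)c(C=O)c2c1C(=O)Oc1c(CO)c(O)c3c(c1O2)[C@@H](O)OC3=O | target

**Totals and risks**

Total steps: 18 (17 reactions and one diastereomer separation). Longest linear sequence: 13 steps (12 → 29, steps 6–12 and 13–18); the ring A branch (1 → 11) is 5 steps.

The three steps most likely to fail:

Risk A, step 12 (formylation at the crowded position between OH and the ester). Fallback: set out from 21. A second Mannich reaction (Eschenmoser's salt, K2CO3, MeCN) puts the small iminium electrophile ortho to the phenol and gives the Mannich base F1. MeI gives the trimethylammonium iodide F2, which on warming with aqueous NaHCO3 in MeCN exchanges NMe3 for water to give the hydroxymethyl phenol 22, now isolated. MnO2 in CH2Cl2 oxidises the benzylic alcohol, and the route is rejoined at 23.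

Risk B, step 13 (SNAr giving a tetra-ortho-substituted diaryl ether from a weakly nucleophilic, salicylaldehyde-type phenoxide). Fallback: set out from 23. The aldehyde is masked with 1,2-bis(trimethylsilyloxy)ethane and catalytic TMSOTf (CH2Cl2, −78 °C) to give the dioxolane phenol F3, whose phenoxide is no longer conjugated to a carbonyl group. SNAr with 11 (Cs2CO3, DMSO, 40 °C) gives the dioxolane diaryl ether F4, and PPTS in wet acetone removes the acetal, rejoining the route at 24.

Risk C, step 18 (hydrogenolysis may also reduce the aryl aldehyde, the ortho-hydroxybenzyl alcohol or the benzylic acetal C–O bonds, and the freed lactol epimerises if handled warm or basic). Fallback: set out from 28 and replace reductive by Lewis-acid cleavage. BCl3 with pentamethylbenzene as cation scavenger (CH2Cl2, −78 °C) cleaves the two benzyl ethers and the PhCH(CH3)–O bond on the side of the stabilised benzylic cation, not at the acyloxy-substituted acetal carbon. Aqueous work-up at 0 °C gives 29 directly, with no new isolated compound.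

**Further compounds**

F1 | step 12 | allyl 2,4-bis(allyloxy)-3-[(benzyloxy)methyl]-6-[(dimethylamino)methyl]-5-hydroxybenzoate | C=CCOC(=O)c1c(CN(C)C)c(O)c(OCC=C)c(COCc2ccccc2)c1OCC=C
F2 | step 12 | trimethylammonium iodide of F1 | C=CCOC(=O)c1c(C[N+](C)(C)C)c(O)c(OCC=C)c(COCc2ccccc2)c1OCC=C.[I-]
F3 | step 13 | allyl 2,4-bis(allyloxy)-3-[(benzyloxy)methyl]-6-(1,3-dioxolan-2-yl)-5-hydroxybenzoate | C=CCOC(=O)c1c(C2OCCO2)c(O)c(OCC=C)c(COCc2ccccc2)c1OCC=C
F4 | step 13 | dioxolane analogue of 24 (ring B formyl group as 1,3-dioxolane) | C=CCOC(=O)c1c(C)cc(OCc2ccccc2)c(C=O)c1Oc1c(C2OCCO2)c(C(=O)OCC=C)c(OCC=C)c(COCc2ccccc2)c1OCC=C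
F0 | step 18 | none | none
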